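**Assumption:** The target is achiral (no stereocentres; the 2,2-dimethylchromene and the prenyl alkene have no E/Z issue), so "single enantiomer" is moot. The only stereocentre in the route is the carbinol in 13, which is racemic and destroyed in Step 9.

## Retrosynthetic overview
1. The target comes from global removal of three MOM groups from the protected 3-prenylchromone **15**.
2. The bold key step is a single Au(I)-catalysed 6-endo oxa-cyclisation of an o-(1,1-dimethylallyl)oxy aryl ynone **14**. The γ-pyrone ring closes and the 3-prenyl group is delivered by a 1,3-allyl shift in the same step, so no late C3 functionalisation is needed.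
3. Ynone **14** comes from adding the B-ring terminal alkyne **8** to the A-ring aldehyde **12**, then oxidising.
4. The B-ring chromene is made from 2,4-dihydroxybenzaldehyde by propargyl-ether Claisen/6π-electrocyclisation. The A-ring fragment comes from 2,4,6-trihydroxybenzaldehyde.
5. Ring-forming order: pyran of the B ring, then ynone assembly, then the pyrone ring with its prenyl group (Au step), then deprotection.

## Route

**Step 1**
Reactants: **1** 2,4-dihydroxybenzaldehyde; **2** 3-chloro-3-methylbut-1-yne
Product: **3** 2-hydroxy-4-[(2-methylbut-3-yn-2-yl)oxy]benzaldehyde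
Conditions: CuCl2·2H2O (cat.), DBU, MeCN, 0 °C to rt
Reagents that add atoms: **2**, C#CC(C)(C)Cl
Why: The 4-OH is the more acidic phenol and the 2-OH is locked in a chelate with the CHO, so Cu-mediated O-propargylation of a tertiary propargyl chloride (Godfrey-type etherification) occurs selectively at O4.

**Step 2**
Reactants: **3**
Product: **4** 5-hydroxy-2,2-dimethyl-2H-chromene-6-carbaldehyde
Conditions: PhNEt2, 210 °C, sealed tube, 3 h
Reagents that add atoms: none
Why: Aryl propargyl ether aromatic Claisen rearrangement, then enolisation, 1,5-H shift and 6π-oxa-electrocyclisation; cyclisation at C3 (angular) is favoured because the chelate-fixed C3=C4 bond has the higher double-bond order, and the minor linear isomer is removed by chromatography.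

**Step 3**
Reactants: **4**; **5** chloromethyl methyl ether (MOMCl)
Product: **6** 5-(methoxymethoxy)-2,2-dimethyl-2H-chromene-6-carbaldehyde
Conditions: NaH, DMF, 0 °C, then MOMCl, 0 °C to rt
Reagents that add atoms: **5**, ClCOC
Why: Simple Williamson-type MOM protection of the chelated phenol, which keeps it inert to the acetylide and the Au catalyst later.

**Step 4**
Reactants: **6**; **7** dimethyl (1-diazo-2-oxopropyl)phosphonate (Ohira–Bestmann reagent)
Product: **8** 6-ethynyl-5-(methoxymethoxy)-2,2-dimethyl-2H-chromene
Conditions: K2CO3, MeOH, rt, 6 h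
Reagents that add atoms: **7**, COP(=O)(OC)C(=[N+]=[N-])C(C)=O (supplies the terminal alkyne carbon)
Why: Ohira–Bestmann homologation converts the aldehyde to the terminal alkyne under base-only conditions that leave the MOM ether and the chromene alkene untouched.

**Step 5**
Reactants: **9** 2,4,6-trihydroxybenzaldehyde; **5** MOMCl
Product: **10** 2-hydroxy-4,6-bis(methoxymethoxy)benzaldehyde
Conditions: MOMCl (2.2 equiv), iPr2NEt, CH2Cl2, 0 °C
Reagents that add atoms: **5**, ClCOC
Why: The 4-OH and one of the two equivalent 2/6-OH groups are alkylated, while the remaining OH stays chelated to the CHO, which both desymmetrises the ring and leaves the future ring-oxygen free.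

**Step 6**
Reactants: **10**; **2** 3-chloro-3-methylbut-1-yne
Product: **11** 2-[(2-methylbut-3-yn-2-yl)oxy]-4,6-bis(methoxymethoxy)benzaldehyde
Conditions: CuCl2·2H2O (cat.), DBU, MeCN, 0 °C to rt
Reagents that add atoms: **2**, C#CC(C)(C)Cl
Why: The same Cu/DBU tertiary propargylation works on hindered, chelated phenols and installs the masked tertiary allyl group.

**Step 7**
Reactants: **11**
Product: **12** 2-[(2-methylbut-3-en-2-yl)oxy]-4,6-bis(methoxymethoxy)benzaldehyde
Conditions: H2 (1 atm), Lindlar catalyst, quinoline, EtOAc, rt, short reaction time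
Reagents that add atoms: none (H2 only)
Why: Lindlar semihydrogenation stops at the terminal alkene. The aldehyde and MOM groups survive, and the B-ring chromene alkene is not yet present, so nothing else can be reduced.

**Step 8**
Reactants: **8**; **12**
Product: **13** 1-[2-(1,1-dimethylallyloxy)-4,6-bis(MOMO)phenyl]-3-[5-(MOMO)-2,2-dimethyl-2H-chromen-6-yl]prop-2-yn-1-ol (racemic)
Conditions: n-BuLi, THF, −78 °C (acetylide formation), then add **12**, −78 °C to 0 °C
Reagents that add atoms: none (n-BuLi only deprotonates; Li is lost on work-up)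
Why: 1,2-Addition of a lithium acetylide to an aryl aldehyde; the new carbinol stereocentre is transient and racemic.

**Step 9**
Reactants: **13**
Product: **14** 1-[2-(1,1-dimethylallyloxy)-4,6-bis(MOMO)phenyl]-3-[5-(MOMO)-2,2-dimethyl-2H-chromen-6-yl]prop-2-yn-1-one
Conditions: Dess–Martin periodinane, NaHCO3, CH2Cl2, 0 °C to rt
Reagents that add atoms: none
Why: Mild, non-acidic oxidation of the propargylic alcohol to the ynone leaves the allyl aryl ether, MOM groups and chromene intact, and removes the carbinol stereocentre.

**Step 10**
Reactants: **14**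
Product: **15** 3-prenyl-5,7-bis(MOMO)-2-[5-(MOMO)-2,2-dimethyl-2H-chromen-6-yl]-4H-chromen-4-one (isomer of 14)
Conditions: IPrAuCl (5 mol%), AgNTf2 (5 mol%), 4 Å MS, 1,2-DCE, 40 °C
Reagents that add atoms: none (isomerisation)
Why: Proposed new method: Au(I) activates the ynone alkyne, the ortho ether oxygen attacks the electrophilic β-carbon (6-endo, Michael-polarised) to give an aryl/tert-allyl oxonium with a C3–Au vinyl. The tert-allyl group then transfers to C3 through its CH2 terminus, by concerted [3,3] or ion-pair 1,3-shift, so the 1,1-dimethylallyl ether delivers the linear prenyl group, and Au(I) is regenerated. The closest known reactions are Au/Pt-catalysed cyclisation/1,3-allyl migration of o-alkynylphenyl allyl ethers to 3-allylbenzofurans, and iodocyclisation of o-alkoxyaryl ynones to 3-iodochromones.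

**Step 11**
Reactants: **15**
Product: **16** Kuwanon B (target): 3-prenyl-5,7-dihydroxy-2-(5-hydroxy-2,2-dimethyl-2H-chromen-6-yl)chromen-4-one
Conditions: 2 M HCl, MeOH/THF (1:1), 45 °C, 4 h
Reagents that add atoms: none (water and methanol only hydrolyse the MOM acetals)
Why: Acidolysis of aryl MOM acetals, with the 5-OMOM and chelated groups cleaving easily, and the chromene, prenyl alkene and chromone tolerating brief mild acid.

## Compound list
1 | 2,4-dihydroxybenzaldehyde | O=Cc1ccc(O)cc1O | starting material
2 | 3-chloro-3-methylbut-1-yne | C#CC(C)(C)Cl | starting material (reagent)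
3 | 2-hydroxy-4-[(2-methylbut-3-yn-2-yl)oxy]benzaldehyde | O=Cc1ccc(OC(C)(C)C#C)cc1O | intermediate
4 | 5-hydroxy-2,2-dimethyl-2H-chromene-6-carbaldehyde | O=Cc1ccc2OC(C)(C)C=Cc2c1O | intermediate
5 | chloromethyl methyl ether (MOMCl) | ClCOC | starting material (reagent)
6 | 5-(methoxymethoxy)-2,2-dimethyl-2H-chromene-6-carbaldehyde | O=Cc1ccc2OC(C)(C)C=Cc2c1OCOC | intermediate
7 | dimethyl (1-diazo-2-oxopropyl)phosphonate | COP(=O)(OC)C(=[N+]=[N-])C(C)=O | starting material (reagent)
8 | 6-ethynyl-5-(methoxymethoxy)-2,2-dimethyl-2H-chromene | C#Cc1ccc2OC(C)(C)C=Cc2c1OCOC | intermediate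
9 | 2,4,6-trihydroxybenzaldehyde | O=Cc1c(O)cc(O)cc1O | starting material
10 | 2-hydroxy-4,6-bis(methoxymethoxy)benzaldehyde | O=Cc1c(O)cc(OCOC)cc1OCOC | intermediate
11 | 2-(2-methylbut-3-yn-2-yloxy)-4,6-bis(MOMO)benzaldehyde | O=Cc1c(OC(C)(C)C#C)cc(OCOC)cc1OCOC | intermediate
12 | 2-(2-methylbut-3-en-2-yloxy)-4,6-bis(MOMO)benzaldehyde | O=Cc1c(OC(C)(C)C=C)cc(OCOC)cc1OCOC | intermediate
13 | propargylic alcohol (racemic carbinol) | OC(C#Cc1ccc2OC(C)(C)C=Cc2c1OCOC)c1c(OC(C)(C)C=C)cc(OCOC)cc1OCOC | intermediate
14 | aryl ynone | O=C(C#Cc1ccc2OC(C)(C)C=Cc2c1OCOC)c1c(OC(C)(C)C=C)cc(OCOC)cc1OCOC | intermediate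
15 | tris-MOM 3-prenylflavone | CC(C)=CCc1c(-c2ccc3OC(C)(C)C=Cc3c2OCOC)oc2cc(OCOC)cc(OCOC)c2c1=O | intermediate
16 | Kuwanon B (target, achiral) | CC(C)=CCc1c(-c2ccc3c(c2O)C=CC(C)(C)O3)oc2cc(O)cc(O)c2c1=O | target

## Step count
Total steps: 11. Longest linear sequence: 8 steps (1→2→3→4→8→9→10→11); the A-ring arm is 3 steps (5→6→7) and joins at Step 8.

## Three steps most likely to fail
1. **Step 10 (Au cascade).** Possible problems are premature ionisation of the tertiary allyl ether, 5-exo (aurone) closure, or simple 3-H flavone formation.
   Fallback: abandon the cascade and use the Baker–Venkataraman route. Make the 2-hydroxy-4,6-bis(MOMO)acetophenone A-ring and the B-ring acid chloride from aldehyde **6**, then C-prenylate the 1,3-diketone and cyclodehydrate.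
2. **Step 2 (Claisen regiochemistry).** Angular versus linear chromene selectivity may be poor.
   Fallback: use directed ortho-metalation of 1,3-bis(MOMO)benzene, which lithiates at C2 between the two oxygens. Quench with prenyl bromide/CuI, formylate at C4, then close the pyran by DDQ dehydrocyclisation of the 2-hydroxy-3-prenyl arene.
3. **Step 7 (Lindlar on a tertiary allylic aryl ether).** Pd may ionise or over-reduce the product.
   Fallback: skip the reduction, carry propargyl ether **11** through Steps 8–9 and into the Au step, where propargyl transfer gives a 3-(3-methylbuta-1,2-dienyl)chromone. Then selectively hydrogenate the less hindered allene C=C with Wilkinson's catalyst to give the prenyl group.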